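**Assumption:** the SMILES is read as the (6S,7R)-acid with 1(10)Z,2Z,4E alkenes. Ring atoms are labelled C1–C10: C4 carries CO2H (C18), C5 carries CH2OAc (C19), C8 carries CH3, C9 carries CH3 and the furylethyl arm; alkenes are C1=C10 (E), C2=C3 (Z), C4=C5 (Z). Compounds 1, 2, 4, 8, 11, 17, 18 and the tripeptide H-D-Pro-Pro-Glu-NH2 are bought.

## Retrosynthetic overview

1. Target ⇐ macrocyclic butenolide 21: the lactone is saponified and the freed C19–OH acetylated in the same pot.
2. Ten-membered ring ⇐ double Stille "stitching": (Z)-Bu3SnCH=CHSnBu3 joins the E-vinyl iodide (C1) and the α-bromobutenolide (C4). This is the only ring formed; the furan and butenolide rings are bought.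
3. C5–C6 ⇐ B-alkyl Suzuki coupling with 3,4-dibromofuran-2(5H)-one; C10=C1 ⇐ Takai olefination; C6=C7 ⇐ Wittig methylenation.
4. Key bond C8–C9 ⇐ propanal enamine + (E)-nitroalkene 7. The nitroalkene acts as an α-carbonyl-cation (enolonium) equivalent of the later C10 aldehyde (Nef), so two α-carbons are joined and both stereocentres, including the quaternary one, are set in one catalytic step.
5. Nitroalkene 7 ⇐ 4-(furan-3-yl)butan-2-one + CH3NO2 ⇐ furan-3-ylboronic acid + methyl vinyl ketone.

## Route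

**Step 1**
Reactants: 1 furan-3-ylboronic acid; 2 but-3-en-2-one
Product: 3 4-(furan-3-yl)butan-2-one
Conditions: 1 (1.3 equiv), [Rh(cod)OH]2 (1.5 mol %), dioxane/H2O 10:1, 40 °C
Reagents that add atoms: none
Why: Hayashi–Miyaura rhodium-catalysed 1,4-addition of a heteroarylboronic acid to an enone, the rhodium enolate being protonated by water; no stereocentre is formed.

**Step 2**
Reactants: 3 4-(furan-3-yl)butan-2-one; 4 nitromethane
Product: 7 3-[(3E)-3-methyl-4-nitrobut-3-en-1-yl]furan, via nitro alcohol 5 (not isolated), via tertiary mesylate 6 (not isolated)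
Conditions: CH3NO2 (neat), tetramethylguanidine (0.2 equiv), rt; evaporate; MsCl (1.5 equiv), Et3N (3 equiv), CH2Cl2, −20 → 0 °C; SiO2 (E isomer collected)
Reagents that add atoms: none
Why: Henry (nitroaldol) addition to the methyl ketone followed by E1cB loss of mesylate gives the conjugated nitroalkene; the E isomer (furylethyl arm trans to NO2) is separated, and the Z and β,γ isomers are re-equilibrated with Et3N and recycled.

**Step 3 (key step)**
Reactants: 7 3-[(3E)-3-methyl-4-nitrobut-3-en-1-yl]furan; 8 propanal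
Product: 9 (2S,3S)-5-(furan-3-yl)-2,3-dimethyl-3-(nitromethyl)pentanal
Conditions: 8 (3 equiv), H-D-Pro-Pro-Glu-NH2·TFA (10 mol %), N-methylmorpholine (10 mol %), CHCl3/i-PrOH 9:1 (1 M), rt, 72–96 h
Reagents that add atoms: none
Why: Proposed new method: the enamine formed from propanal and the D-proline terminus adds to the nitroalkene, which serves as an enolonium equivalent of the later C10 aldehyde, so the two α-carbons C8 and C9 are joined; the closest known reaction is the peptide- or diarylprolinol-catalysed Michael addition of aldehydes to nitroalkenes, including β,β-disubstituted ones, and the β,β-dialkyl case is the extension; the (R)-pyrrolidine shields one enamine face and sets C8 (2S), while the E geometry places the furylethyl arm anti to NO2 in the synclinal transition state and sets the quaternary C9 (3S); any Z-7 gives a separable C9 epimer, not the enantiomer.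

**Step 4**
Reactants: 9 (2S,3S)-5-(furan-3-yl)-2,3-dimethyl-3-(nitromethyl)pentanal
Product: 10 3-[(3S,4R)-3,4-dimethyl-3-(nitromethyl)hex-5-en-1-yl]furan
Conditions: Ph3PCH3Br (2.6 equiv), KN(SiMe3)2 (2.5 equiv), THF, −78 → 0 °C (aldehyde added to the ylide); aq NH4Cl
Reagents that add atoms: methyltriphenylphosphonium bromide, C[P+](c1ccccc1)(c1ccccc1)c1ccccc1.[Br-]
Why: Wittig methylenation of the hindered α-branched aldehyde; the first equivalent of ylide only deprotonates CH2NO2 (restored by the NH4Cl quench) and the low temperature keeps C8 from epimerising (the descriptor changes to R only through CIP priorities).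

**Step 5**
Reactants: 10 3-[(3S,4R)-3,4-dimethyl-3-(nitromethyl)hex-5-en-1-yl]furan; 11 3,4-dibromofuran-2(5H)-one
Product: 13 3-bromo-4-[(3R,4S)-6-(furan-3-yl)-3,4-dimethyl-4-(nitromethyl)hexyl]furan-2(5H)-one, via alkylborane 12 (not isolated)
Conditions: 9-BBN (1.3 equiv), THF, rt, 4 h; then 11 (1.2 equiv), Pd(dppf)Cl2 (5 mol %), AsPh3 (10 mol %), K3PO4 (3 M aq, 2.5 equiv), THF/DMF, 0 °C → rt; aq NH4Cl
Reagents that add atoms: none
Why: 9-BBN hydroborates only the terminal alkene (anti-Markovnikov) and the B-alkyl Suzuki–Miyaura coupling takes place at the more electrophilic C–Br β to the lactone carbonyl, leaving the α-bromide for step 9; the hindered neopentyl nitronate formed by the base is a spectator.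

**Step 6**
Reactants: 13 3-bromo-4-[(3R,4S)-6-(furan-3-yl)-3,4-dimethyl-4-(nitromethyl)hexyl]furan-2(5H)-one
Product: 15 (2S,3R)-5-(4-bromo-5-oxo-2,5-dihydrofuran-3-yl)-2-[2-(furan-3-yl)ethyl]-2,3-dimethylpentanal, via sodium nitronate 14 (not isolated)
Conditions: NaOMe (1.05 equiv), MeOH, 0 °C, 15 min; then TiCl3 (aq, 4 equiv), NH4OAc buffer (pH 5–6), THF/H2O, 0 °C → rt
Reagents that add atoms: water, O
Why: Nef reaction in its reductive titanium trichloride (McMurry) form: the nitronate is reduced to the imine and hydrolysed near neutral pH, which spares the furan and the bromobutenolide; the α-quaternary aldehyde cannot epimerise.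

**Step 7**
Reactants: 15 (2S,3R)-5-(4-bromo-5-oxo-2,5-dihydrofuran-3-yl)-2-[2-(furan-3-yl)ethyl]-2,3-dimethylpentanal
Product: 16 3-bromo-4-[(3R,4S,5E)-4-[2-(furan-3-yl)ethyl]-6-iodo-3,4-dimethylhex-5-en-1-yl]furan-2(5H)-one
Conditions: CrCl2 (8 equiv), CHI3 (3 equiv), dioxane/THF 6:1, 0 °C → rt, dark
Reagents that add atoms: iodoform, IC(I)I
Why: Takai olefination: the gem-dichromium species from CHI3 adds to the aldehyde and elimination gives the E-vinyl iodide, the bulky α-quaternary centre reinforcing E selectivity; the lactone and the vinylic C–Br are inert to CrCl2 without nickel.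

**Step 8**
Reactants: 17 hexabutylditin; 18 acetylene
Product: 19 (Z)-1,2-bis(tributylstannyl)ethene
Conditions: Pd(PPh3)4 (1 mol %), C2H2 (1 atm), dioxane, 60 °C
Reagents that add atoms: none
Why: palladium-catalysed syn-addition of the Sn–Sn bond across the alkyne (distannylation) gives only the Z isomer.

**Step 9**
Reactants: 16 3-bromo-4-[(3R,4S,5E)-4-[2-(furan-3-yl)ethyl]-6-iodo-3,4-dimethylhex-5-en-1-yl]furan-2(5H)-one; 19 (Z)-1,2-bis(tributylstannyl)ethene
Product: 21 (6R,7S,8E,10Z)-7-[2-(furan-3-yl)ethyl]-6,7-dimethyl-4,5,6,7-tetrahydrocyclodeca[c]furan-1(3H)-one, via dienylstannane 20 (not isolated)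
Conditions: Pd2(dba)3 (10 mol %), AsPh3 (0.4 equiv), i-Pr2NEt (2 equiv), DMF/THF 1:1 (1 mM), 19 (1.05 equiv) added over 10 h, 25 → 50 °C
Reagents that add atoms: none
Why: double Stille coupling ("stitching" macrocyclisation): the vinyl iodide couples first with one stannyl end, then the dienylstannane closes the ten-membered ring onto the α-bromobutenolide under high dilution; both couplings retain alkene geometry, giving C1=C10 E and C2=C3 Z.

**Step 10**
Reactants: 21 (6R,7S,8E,10Z)-7-[2-(furan-3-yl)ethyl]-6,7-dimethyl-4,5,6,7-tetrahydrocyclodeca[c]furan-1(3H)-one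
Product: 23 (1(10)Z,2Z,4E,6S,7R)-10-(acetoxymethyl)-6-[2-(furan-3-yl)ethyl]-6,7-dimethylcyclodeca-1(10),2,4-triene-1-carboxylic acid, via lithium hydroxy carboxylate 22 (not isolated)
Conditions: LiOH·H2O (1.05 equiv), THF/H2O 3:1, 0 °C; evaporate, toluene azeotrope; Ac2O (5 equiv), DMAP (0.1 equiv), pyridine, −20 → 0 °C; H2O, then cold dilute HCl to pH 4
Reagents that add atoms: lithium hydroxide, [Li+].[OH-]; acetic anhydride, CC(=O)OC(C)=O
Why: saponification opens the butenolide to the (Z)-hydroxy carboxylate, and DMAP-catalysed acetylation of the primary allylic alcohol is expected to be faster than activation of the hindered, conjugated lithium carboxylate, so relactonisation is outrun; the tetrasubstituted Z-alkene is configurationally fixed.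

## Compound list

1 | furan-3-ylboronic acid | OB(O)c1ccoc1 | starting material
2 | but-3-en-2-one (methyl vinyl ketone) | CC(=O)C=C | starting material
3 | 4-(furan-3-yl)butan-2-one | CC(=O)CCc1ccoc1 | intermediate
4 | nitromethane | C[N+](=O)[O-] | starting material
5 | 4-(furan-3-yl)-2-methyl-1-nitrobutan-2-ol (racemic) | CC(O)(CCc1ccoc1)C[N+](=O)[O-] | intermediate
6 | 4-(furan-3-yl)-2-methyl-1-nitrobutan-2-yl methanesulfonate (racemic) | CC(OS(C)(=O)=O)(CCc1ccoc1)C[N+](=O)[O-] | intermediate
7 | 3-[(3E)-3-methyl-4-nitrobut-3-en-1-yl]furan | C/C(CCc1ccoc1)=C\[N+](=O)[O-] | intermediate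
8 | propanal | CCC=O | starting material
9 | (2S,3S)-5-(furan-3-yl)-2,3-dimethyl-3-(nitromethyl)pentanal | [O-][N+](=O)C[C@@](C)(CCc1ccoc1)[C@H](C)C=O | intermediate
10 | 3-[(3S,4R)-3,4-dimethyl-3-(nitromethyl)hex-5-en-1-yl]furan | [O-][N+](=O)C[C@@](C)(CCc1ccoc1)[C@H](C)C=C | intermediate
11 | 3,4-dibromofuran-2(5H)-one | O=C1OCC(Br)=C1Br | starting material
12 | 9-[(3R,4S)-6-(furan-3-yl)-3,4-dimethyl-4-(nitromethyl)hexyl]-9-borabicyclo[3.3.1]nonane | [O-][N+](=O)C[C@@](C)(CCc1ccoc1)[C@H](C)CCB1C2CCCC1CCC2 | intermediate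
13 | 3-bromo-4-[(3R,4S)-6-(furan-3-yl)-3,4-dimethyl-4-(nitromethyl)hexyl]furan-2(5H)-one | [O-][N+](=O)C[C@@](C)(CCc1ccoc1)[C@H](C)CCC1=C(Br)C(=O)OC1 | intermediate
14 | sodium nitronate (aci-nitro salt) of 13 | [Na+].[O-][N+]([O-])=C[C@@](C)(CCc1ccoc1)[C@H](C)CCC1=C(Br)C(=O)OC1 | intermediate
15 | (2S,3R)-5-(4-bromo-5-oxo-2,5-dihydrofuran-3-yl)-2-[2-(furan-3-yl)ethyl]-2,3-dimethylpentanal | O=C[C@@](C)(CCc1ccoc1)[C@H](C)CCC1=C(Br)C(=O)OC1 | intermediate
16 | 3-bromo-4-[(3R,4S,5E)-4-[2-(furan-3-yl)ethyl]-6-iodo-3,4-dimethylhex-5-en-1-yl]furan-2(5H)-one | I/C=C/[C@@](C)(CCc1ccoc1)[C@H](C)CCC1=C(Br)C(=O)OC1 | intermediate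
17 | hexabutylditin | CCCC[Sn](CCCC)(CCCC)[Sn](CCCC)(CCCC)CCCC | starting material
18 | acetylene | C#C | starting material
19 | (Z)-1,2-bis(tributylstannyl)ethene | CCCC[Sn](CCCC)(CCCC)/C=C\[Sn](CCCC)(CCCC)CCCC | intermediate
20 | tributyl[(1Z,3E,5S,6R)-8-(4-bromo-5-oxo-2,5-dihydrofuran-3-yl)-5-[2-(furan-3-yl)ethyl]-5,6-dimethylocta-1,3-dien-1-yl]stannane | CCCC[Sn](CCCC)(CCCC)/C=C\C=C\[C@@](C)(CCc1ccoc1)[C@H](C)CCC1=C(Br)C(=O)OC1 | intermediate
21 | (6R,7S,8E,10Z)-7-[2-(furan-3-yl)ethyl]-6,7-dimethyl-4,5,6,7-tetrahydrocyclodeca[c]furan-1(3H)-one (butenolide fused to the ten-membered triene) | O=C1OCC2=C1/C=C\C=C\[C@@](C)(CCc3ccoc3)[C@H](C)CC2 | intermediate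
22 | lithium (1(10)Z,2Z,4E,6S,7R)-6-[2-(furan-3-yl)ethyl]-10-(hydroxymethyl)-6,7-dimethylcyclodeca-1(10),2,4-triene-1-carboxylate | [Li+].OC/C1=C(C(=O)[O-])/C=C\C=C\[C@@](C)(CCc2ccoc2)[C@H](C)CC1 | intermediate
23 | (1(10)Z,2Z,4E,6S,7R)-10-(acetoxymethyl)-6-[2-(furan-3-yl)ethyl]-6,7-dimethylcyclodeca-1(10),2,4-triene-1-carboxylic acid | CC(=O)OC/C1=C(C(=O)O)/C=C\C=C\[C@@](C)(CCc2ccoc2)[C@H](C)CC1 | target

## Step count and risks

Total step count: 10 (steps 1–10; step 8 is a one-step side branch).
Longest linear sequence: 9 steps (1–7, 9, 10).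

**Three steps most likely to fail**

**Step 3 (key Michael addition).** A β,β-dialkyl nitroalkene is a weak acceptor and may isomerise (E/Z or to the β,γ isomer) under amine catalysis, and discrimination between CH3 and the furylethyl arm rests entirely on alkene geometry. The fallback sets out from 7 and 8 and replaces catalytic enamine activation by a stoichiometric chiral azaenolate. Propanal 8 is condensed with (S)-1-amino-2-(methoxymethyl)pyrrolidine to give propanal SAMP hydrazone F1. F1 is deprotonated with LiN(i-Pr)2 in THF at −78 °C and the lithium azaenolate is added to 7 at −100 → −78 °C, giving after an NH4Cl quench the hydrazone adduct F2; any C9 epimer is removed by chromatography. The auxiliary is then cleaved with aqueous oxalic acid/Et2O (no ozone, because of the furan), which returns to the route at 9.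

**Step 9 (stitching macrocyclisation).** Closing a strained ten-membered E,Z,Z-triene by Stille coupling competes with oligomerisation and protodestannylation. The fallback sets out from aldehyde 15 and moves the ring closure to the C10=C1 bond. The α-bromide of 15 is coupled with (Z)-3-(tributylstannyl)prop-2-en-1-ol (Pd2(dba)3, AsPh3, CuI, NMP, 40 °C) to give the (Z)-allylic alcohol F3. MsCl/Et3N converts it into the allylic mesylate F4, which is treated at once with PBu3 in MeCN to give the allyltributylphosphonium methanesulfonate F5. KOt-Bu in THF at 1 mM then effects an intramolecular, E-selective Wittig reaction with the C10 aldehyde and returns to the route at 21.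

**Step 10 (lactone opening and acetylation).** If the carboxylate is activated by Ac2O before the alcohol is acetylated, the butenolide 21 simply re-forms. The fallback sets out from 21 and protects the acid before acetylation. LiOH gives 22 as in the main route; the dry salt is alkylated with 2-(trimethylsilyl)ethoxymethyl chloride in DMF at 0 °C to give the hydroxy SEM ester F6, which is acetylated at once (Ac2O, pyridine, 0 °C) to the acetoxy SEM ester F7. MgBr2·OEt2 in Et2O at rt removes the SEM ester without touching the acetate, the furan or the triene, and returns to the route at 23.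

## Further compounds

F1 | step 3 | propanal SAMP hydrazone, (2S)-2-(methoxymethyl)-N-[(E)-propylidene]pyrrolidin-1-amine | COC[C@@H]1CCCN1/N=C/CC
F2 | step 3 | SAMP hydrazone of 9, (2S)-N-[(1E,2S,3S)-5-(furan-3-yl)-2,3-dimethyl-3-(nitromethyl)pentylidene]-2-(methoxymethyl)pyrrolidin-1-amine | COC[C@@H]1CCCN1/N=C/[C@@H](C)[C@](C)(CCc2ccoc2)C[N+](=O)[O-]
F3 | step 9 | (2S,3R)-2-[2-(furan-3-yl)ethyl]-5-{4-[(1Z)-3-hydroxyprop-1-en-1-yl]-5-oxo-2,5-dihydrofuran-3-yl}-2,3-dimethylpentanal | O=C[C@@](C)(CCc1ccoc1)[C@H](C)CCC1=C(/C=C\CO)C(=O)OC1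
F4 | step 9 | methanesulfonate of F3 (allylic mesylate) | O=C[C@@](C)(CCc1ccoc1)[C@H](C)CCC1=C(/C=C\COS(C)(=O)=O)C(=O)OC1
F5 | step 9 | tributyl[(2Z)-3-(4-{(3R,4S)-4-formyl-6-(furan-3-yl)-3,4-dimethylhexyl}-2-oxo-2,5-dihydrofuran-3-yl)prop-2-en-1-yl]phosphonium methanesulfonate | O=C[C@@](C)(CCc1ccoc1)[C@H](C)CCC1=C(/C=C\C[P+](CCCC)(CCCC)CCCC)C(=O)OC1.CS(=O)(=O)[O-]
F6 | step 10 | [2-(trimethylsilyl)ethoxy]methyl (1(10)Z,2Z,4E,6S,7R)-6-[2-(furan-3-yl)ethyl]-10-(hydroxymethyl)-6,7-dimethylcyclodeca-1(10),2,4-triene-1-carboxylate | OC/C1=C(C(=O)OCOCC[Si](C)(C)C)/C=C\C=C\[C@@](C)(CCc2ccoc2)[C@H](C)CC1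
F7 | step 10 | [2-(trimethylsilyl)ethoxy]methyl (1(10)Z,2Z,4E,6S,7R)-10-(acetoxymethyl)-6-[2-(furan-3-yl)ethyl]-6,7-dimethylcyclodeca-1(10),2,4-triene-1-carboxylate | CC(=O)OC/C1=C(C(=O)OCOCC[Si](C)(C)C)/C=C\C=C\[C@@](C)(CCc2ccoc2)[C@H](C)CC1
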